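A direct plan would add the lithium enolate of tri-O-benzyl phloroacetophenone A1 to the silyl-protected aldehyde A2, dehydrate the aldol and finish by hydrogenation with hydrogenolysis. The carbinol of A2 would be set by asymmetric allylboration of methyl 11-oxoundecanoate A3. Its weakest points would be:
- the allylboration of an unbranched aldehyde, which would need a stoichiometric pinene-derived borane and would leave no later chance to upgrade the enantiomeric purity;
- the threefold O-benzylation of the hydrogen-bonded phloroglucinol ketone, where C-benzylation and incomplete alkylation of the ortho phenols would compete;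
- the aldol, mesylation, elimination and hydrogenation detour plus the ester-to-alcohol-to-aldehyde redox shuffle, which would spend many steps on one unfunctionalised C–C bond.

**Strategy.** The route never acylates an arene. The benzene ring (C1'–C6', oxygen on C2', C4', C6') together with the ketone carbon C1 on C1' is read as a tetraketide, and the ring is built last. A 3,5,7-trioxo ester, released in the flask from a 6-(2-oxoalkyl)-4-hydroxy-2-pyrone, closes by a biomimetic Claisen condensation. One operation forms the carbocycle, fixes a single acyl group on carbon and unveils three free phenols, so benzylation, enone formation and hydrogenolysis have no counterpart. The ring carbons come from triacetic acid lactone. C13 is bought as an enantiopure epoxide and joined by acetylide opening, which replaces the allylboration.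

Key step: step 4

Assumption: (S)-1,2-epoxypentane is purchased as the single enantiomer and is the only source of chirality. Chain carbons are numbered as in the target (C1 = ketone carbon, C13 = carbinol carbon); the triketo ester is numbered from its ester carbon.

Step 1
Reactants: 1 undec-10-ynoic acid; 2 (S)-1,2-epoxypentane [(2S)-2-propyloxirane]
Product: 4 (13S)-13-hydroxyhexadec-10-ynoic acid, via lithium 11-lithioundec-10-ynoate 3 (not isolated)
Conditions: 1 (1.0 equiv), n-BuLi (2.05 equiv), THF, –78 → 0 °C; DMPU, then 2 (1.3 equiv), 0 °C → rt; 1 M HCl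
Reagents that add atoms: none
Why: Alkylation of a lithium acetylide by a terminal epoxide (SN2 opening at the unsubstituted carbon, assisted by DMPU), in which the second equivalent of n-BuLi metalates the alkyne of the lithium carboxylate and the C–O bond of the purchased stereocentre is never broken, so C13 is delivered as S.

Step 2
Reactants: 4 (13S)-13-hydroxyhexadec-10-ynoic acid
Product: 6 methyl (13S)-13-hydroxyhexadecanoate, via methyl (13S)-13-hydroxyhexadec-10-ynoate 5 (not isolated)
Conditions: HCl (1.25 M in MeOH, 0.1 equiv), MeOH, 50 °C; then 10% Pd/C, H2 (1 atm), rt; filter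
Reagents that add atoms: methanol, CO
Why: Fischer esterification in methanol followed in the same flask by heterogeneous catalytic hydrogenation of the isolated alkyne to the alkane; the homopropargylic carbinol is not activated for hydrogenolysis and no bond at C13 is touched, so it stays S.

Step 3
Reactants: 6 methyl (13S)-13-hydroxyhexadecanoate; 7 triacetic acid lactone (4-hydroxy-6-methyl-2H-pyran-2-one)
Product: 9 4-hydroxy-6-[(14S)-14-hydroxy-2-oxoheptadecyl]-2H-pyran-2-one, via lithium 6-(lithiomethyl)-2-oxo-2H-pyran-4-olate 8 (not isolated)
Conditions: 7 (3.3 equiv), LiN(iPr)2 (6.6 equiv), THF/DMPU, –78 °C, 1 h; then 6 (1.0 equiv) in THF, –78 → 0 °C; 1 M HCl to pH 2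
Reagents that add atoms: none
Why: Claisen-type C-acylation of the lactone dianion at its 6-methyl carbon (the last-formed and most nucleophilic carbanion) by the methyl ester; three equivalents of dianion are used because one is consumed by the C13 hydroxyl and one by the acidic methylene of the product, and the remote lithium alkoxide is otherwise inert.

Step 4
Reactants: 9 4-hydroxy-6-[(14S)-14-hydroxy-2-oxoheptadecyl]-2H-pyran-2-one
Product: 11 (13S)-13-hydroxy-1-(2,4,6-trihydroxyphenyl)hexadecan-1-one, via methyl (19S)-19-hydroxy-3,5,7-trioxodocosanoate 10 (not isolated)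
Conditions: KOMe (8 equiv), dry degassed MeOH, reflux, Ar; then 1 M HCl, 0 °C
Reagents that add atoms: none
Why: Methoxide adds to the lactone carbonyl (pyrone C2) and opens the ring to the potassium polyenolate of triketo ester 10, whose C6 carbanion, flanked by the C5 and C7 ketones, attacks the ester carbonyl C1 and expels methoxide, after which the 2-acylcyclohexane-1,3,5-trione tautomerises to the aromatic ketone. The closest known reaction type is the biomimetic Claisen cyclisation of 3,5,7-triketo esters and of 6-(2-oxoalkyl)-4-hydroxy-2-pyrones to acylphloroglucinols, the laboratory counterpart of the closure carried out by chalcone-synthase-type polyketide synthases. The one ring formed, the benzene ring, closes by a 6-(enolexo)-exo-trig Dieckmann-type condensation that joins the acyl-bearing carbon to the former lactone carbon. No stereocentre is created, and C13, a remote carbinol with no acidifying neighbour, cannot epimerise in base. The selectivity needed is Claisen closure (C6 onto C1) over aldol closure (C2 onto C7, which would give a methyl 6-alkylresorcylate): anhydrous methoxide keeps C1 an ester and not an unreactive carboxylate, the non-chelating potassium counter-ion avoids the chelation that activates the C7 ketone for aldol attack, and only the Claisen product is removed irreversibly as an aromatic triphenoxide. Oxygen is excluded because the electron-rich polyphenoxide is air-sensitive.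

## Compound list

1 | undec-10-ynoic acid | C#CCCCCCCCCC(=O)O | starting material
2 | (S)-1,2-epoxypentane [(2S)-2-propyloxirane] | CCC[C@H]1CO1 | starting material
3 | lithium 11-lithioundec-10-ynoate | [Li]C#CCCCCCCCCC(=O)O[Li] | intermediate
4 | (13S)-13-hydroxyhexadec-10-ynoic acid | CCC[C@H](O)CC#CCCCCCCCCC(=O)O | intermediate
5 | methyl (13S)-13-hydroxyhexadec-10-ynoate | CCC[C@H](O)CC#CCCCCCCCCC(=O)OC | intermediate
6 | methyl (13S)-13-hydroxyhexadecanoate | CCC[C@H](O)CCCCCCCCCCCC(=O)OC | intermediate
7 | triacetic acid lactone (4-hydroxy-6-methyl-2H-pyran-2-one) | CC1=CC(O)=CC(=O)O1 | starting material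
8 | lithium 6-(lithiomethyl)-2-oxo-2H-pyran-4-olate | [Li]CC1=CC(O[Li])=CC(=O)O1 | intermediate
9 | 4-hydroxy-6-[(14S)-14-hydroxy-2-oxoheptadecyl]-2H-pyran-2-one | CCC[C@H](O)CCCCCCCCCCCC(=O)CC1=CC(O)=CC(=O)O1 | intermediate
10 | methyl (19S)-19-hydroxy-3,5,7-trioxodocosanoate | CCC[C@H](O)CCCCCCCCCCCC(=O)CC(=O)CC(=O)CC(=O)OC | intermediate
11 | (13S)-13-hydroxy-1-(2,4,6-trihydroxyphenyl)hexadecan-1-one | CCC[C@H](O)CCCCCCCCCCCC(=O)c1c(O)cc(O)cc1O | target

Total step count: 4. Longest linear sequence: 4 steps (1 → 4 → 6 → 9 → 11); lactone 7 enters at step 3.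

Steps most likely to fail:

Step 4. The open triketo ester may close in the aldol mode instead of the Claisen mode, be cleaved by retro-Claisen fragmentation, or be diverted to an unreactive carboxylate by adventitious hydroxide. The fallback buys the ring instead of building it, and sets out from 6. Saponification (LiOH, THF/H2O) would give (13S)-13-hydroxyhexadecanoic acid F1. Acetylation (Ac2O, pyridine, aqueous work-up) would give (13S)-13-(acetyloxy)hexadecanoic acid F2, and (COCl)2 with catalytic DMF would give (13S)-13-(acetyloxy)hexadecanoyl chloride F3. Friedel–Crafts C-acylation of phloroglucinol (AlCl3, PhNO2/CH2Cl2, 0 °C → rt) would give (4S)-16-oxo-16-(2,4,6-trihydroxyphenyl)hexadecan-4-yl acetate F4. Methanolysis (K2CO3, MeOH) would then come back to the route at 11.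

Step 3. Proton transfer from the ester α-position or the free hydroxyl may quench the poorly soluble dianion faster than it is C-acylated, leaving low conversion. The fallback replaces the acylation by an aldol addition and oxidation, and sets out from 6. Silylation (TBSCl, imidazole, DMF) would give methyl (13S)-13-[(tert-butyldimethylsilyl)oxy]hexadecanoate F5. Half-reduction (iBu2AlH, CH2Cl2, –78 °C) would give (13S)-13-[(tert-butyldimethylsilyl)oxy]hexadecanal F6. Addition of dianion 8 to this non-acidic electrophile would give 6-[(14S)-14-[(tert-butyldimethylsilyl)oxy]-2-hydroxyheptadecyl]-4-hydroxy-2H-pyran-2-one F7 as a mixture of carbinol epimers. Dess–Martin oxidation would give 6-[(14S)-14-[(tert-butyldimethylsilyl)oxy]-2-oxoheptadecyl]-4-hydroxy-2H-pyran-2-one F8. Desilylation (aqueous HF, MeCN) would come back to the route at 9.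

Step 1. The aggregated dilithio acetylide-carboxylate may open the epoxide only sluggishly, so that base-induced oligomerisation of the epoxide competes. The fallback forms the C10–C11 bond by olefin metathesis instead, and sets out from 2. Opening with vinylmagnesium bromide and catalytic CuI (THF, –30 °C) would give (4S)-hept-1-en-4-ol F9. Cross-metathesis with commercial methyl undec-10-enoate (second-generation Grubbs catalyst, CH2Cl2, 40 °C) would give methyl (13S)-13-hydroxyhexadec-10-enoate F10 as an E/Z mixture, which is immaterial. Hydrogenation (H2, 10% Pd/C, EtOAc) would come back to the route at 6.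

## Further compounds

F1 | step 4 | (13S)-13-hydroxyhexadecanoic acid | CCC[C@H](O)CCCCCCCCCCCC(=O)O
F2 | step 4 | (13S)-13-(acetyloxy)hexadecanoic acid | CCC[C@H](OC(C)=O)CCCCCCCCCCCC(=O)O
F3 | step 4 | (13S)-13-(acetyloxy)hexadecanoyl chloride | CCC[C@H](OC(C)=O)CCCCCCCCCCCC(=O)Cl
F4 | step 4 | (4S)-16-oxo-16-(2,4,6-trihydroxyphenyl)hexadecan-4-yl acetate | CCC[C@H](OC(C)=O)CCCCCCCCCCCC(=O)c1c(O)cc(O)cc1O
F5 | step 3 | methyl (13S)-13-[(tert-butyldimethylsilyl)oxy]hexadecanoate | CCC[C@H](O[Si](C)(C)C(C)(C)C)CCCCCCCCCCCC(=O)OC
F6 | step 3 | (13S)-13-[(tert-butyldimethylsilyl)oxy]hexadecanal | CCC[C@H](O[Si](C)(C)C(C)(C)C)CCCCCCCCCCCC=O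
F7 | step 3 | 6-[(14S)-14-[(tert-butyldimethylsilyl)oxy]-2-hydroxyheptadecyl]-4-hydroxy-2H-pyran-2-one (carbinol epimer mixture) | CCC[C@H](O[Si](C)(C)C(C)(C)C)CCCCCCCCCCCC(O)CC1=CC(O)=CC(=O)O1
F8 | step 3 | 6-[(14S)-14-[(tert-butyldimethylsilyl)oxy]-2-oxoheptadecyl]-4-hydroxy-2H-pyran-2-one | CCC[C@H](O[Si](C)(C)C(C)(C)C)CCCCCCCCCCCC(=O)CC1=CC(O)=CC(=O)O1
F9 | step 1 | (4S)-hept-1-en-4-ol | CCC[C@H](O)CC=C
F10 | step 1 | methyl (13S)-13-hydroxyhexadec-10-enoate (E/Z mixture) | CCC[C@H](O)CC=CCCCCCCCCC(=O)OC
A1 | direct plan | 1-[2,4,6-tris(benzyloxy)phenyl]ethan-1-one | CC(=O)c1c(OCc2ccccc2)cc(OCc2ccccc2)cc1OCc1ccccc1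
A2 | direct plan | (11S)-11-[(tert-butyldimethylsilyl)oxy]tetradecanal | CCC[C@H](O[Si](C)(C)C(C)(C)C)CCCCCCCCCC=O
A3 | direct plan | methyl 11-oxoundecanoate | COC(=O)CCCCCCCCCC=O
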